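Convention used throughout: atoms carry tetrahydrochromone numbers (O1, C2–C4, C4a, C5–C8, C8a), primes mark the aromatic chromone, β is the face of the carbocycle that carries the C6 and C7 oxygens and α is the opposite face.

## The problem

The target 22 is an ether-linked dimer: a 5,6,7,8-tetrahydro-2-(2-phenylethyl)chromone, whose carbocycle (C4a, C5–C8, C8a) is fused to a γ-pyranone through the C4a=C8a double bond, is bound through the oxygen on C5 to C6' of a 7'-hydroxy-2-(2-phenylethyl)chromone. The four contiguous stereocentres are (5S,6S,7R,8S): the oxygens on C6 and C7 are cis (β), those on C5 and C8 are cis to each other on the α face, so each oxygen is trans to its neighbour. Once C6 and C7 are tied into a cis-fused acetonide they can direct any bond formation at C5 or C8 to the α face, so they must be installed first and in absolute form. Five of the six ring carbons (C5–C8 and C8a) bear oxygen and only C4a bears carbon; C5 and C8a flank C4a almost symmetrically, so the pyranone oxygen has to be steered to C8a and not to C5. The C5–O(aryl) bond is the fragile point: it is allylic to the enol-ether double bond C4a=C8a (ionisation assisted by O1, hydrogenolysis), it becomes a β-leaving group whenever C4a is sp3 next to a carbonyl, and the polyol ring aromatises by elimination under strong acid, base or heat. The enabling feature is that the 1,4-cis oxygens on C5 and C8 flank C4a=C8a and lie anti to the 6,7-cis pair. This is the imprint of dioxygen bridging the termini of a cyclohexa-1,3-diene (C5=C4a–C8a=C8) on the face opposite a 6,7-acetonide, and such a diene diol is available as one enantiomer from microbial arene oxidation.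

## Retrosynthesis

**Last step.** 22 is taken back to its protected form 21 (6,7-acetonide, 8-O-silyl, 7'-O-methoxymethyl). No skeletal bond is cut. All three groups fall in one mild aqueous acid treatment; benzyl ethers were rejected because hydrogenolysis would endanger the allylic C5–O bond and the pyranone double bonds.

**C5–O(aryl).** 21 is cut at the C5–O bond into the 5β-alcohol 14 and the phenol 20. The neighbouring cut, O–C6' of the arene, would need substitution at an unactivated, ortho-substituted aryl carbon. An epoxide opening at C5 would need a free C6 oxygen and so give up the acetonide that controls the stereochemistry. Displacement at C5 with inversion lets the nucleophile enter on the α face, anti to the acetonide, and needs exactly the alcohol that hydride reduction gives. The cut divides the molecule into a C26 and a C19 half. The forward reaction must invert an activated secondary carbinol cleanly, without ionisation or elimination.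

**C5–H.** 14 comes from the 4,5-dione 13 by reduction at C5. The ketone is the natural precursor because C5 leaves the key step at the carbonyl oxidation level. The forward reaction must reduce C5 in preference to the pyranone carbonyl and deliver hydride to the α face.

**Pyranone ring (O1–C8a and C4–C4a).** 13 is cut into the enaminone 8 and the acylketene 12, released from the dioxinone 11. Two neighbouring cuts were weighed:
- Acylating C4a of the enone 5 leads through a 2-acyl-2-enone, a cross-conjugated, doubly activated acceptor that then still needs water added at C8a and hydrogen removed.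
- Closing a 2-acyl-1,3-dione would treat the C5 and C8a carbonyls alike and give both fusion senses.

In 8 the two positions are different functional groups (C5 carbonyl, C8a C–N), so O1 can only end on C8a. The precursors are much simpler: a vinylogous amide built on the single carbocycle and a C11 ketene. The forward reaction must acylate C4a, close oxygen on C8a and expel the amine.

**C8a–N from C8a–H.** 8 comes from the 3-(phenylthio) enone 7 by amine exchange, and 7 from the enone 5 (through the adduct 6) by thia-Michael addition and oxidation. This raises the β-carbon C8a to the ketone oxidation level regiospecifically, which a route through the free 1,3-dione could not guarantee.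

**Peroxide collapse.** 5 is the silyl ether of the hydroxy enone 4, and 4 arises from the bromo endoperoxide 3 by reduction of the O–O bond. The bromine on C5 decides that C5, not C8, becomes the ketone, while C8 keeps its oxygen and configuration.

**Key cut (C5–O and C8–O).** 3 is opened to the diene acetonide 2, made in one step from the diene diol 1. Both C–O bonds and the C8 stereocentre come from one cycloaddition, on the face opposite the acetonide. The mapping was checked: the bromine of 1 marks C5 and its carbinol carbons become C6 and C7, which gives the (6S,7R,8S) series of 22; the reverse mapping would give the enantiomer.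

**Side fragments.** 20 comes from the catechol 19 by selective 7-O-alkylation, 19 from the dimethyl ether 18, and 18 from the acetophenone 15 and the ester 16 through the diketone 17 (Claisen condensation, cyclodehydration). 11 comes from the dioxinone 9 and the bromide 10 by γ-alkylation.

## Roads not taken

**Alternative 1:** The carbocycle is cut at C5–C6 and C7–C8. This leaves a monocyclic pyranone aldehyde, 2-(benzyloxymethyl)-3-formyl-6-(2-phenylethyl)-4H-pyran-4-one (A1), and a two-carbon dienophile, (E)-1,2-bis(phenylsulfonyl)ethene (A2).

In the forward step, irradiation of A1 at 365 nm in the presence of titanium tetraisopropoxide A3 and a chiral diol ligand would move a hydrogen from the benzyloxymethyl carbon (future C8) to the formyl oxygen. The hydroxy-ortho-quinodimethane would then add A2 to give the bis-sulfone A4.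

- Merits: the pyranone is present from the start, so the C5/C8a differentiation never arises. The route is convergent and short. C5–OH and C8–OBn are born differentiated and cis.
- Weak points:
  - Photoenolisation–Diels–Alder chemistry is established for ortho-alkyl aryl carbonyls. A 4-pyranone has its own photorearrangements, and enantiocontrol by a chiral diolate made from the alkoxide A3 is unproven for this chromophore, yet the whole absolute configuration would rest on it.
  - C6 and C7 arrive as sulfones. They need reductive elimination and a cis-dihydroxylation, passing through a 5,8-dioxygenated dihydrochromone that can aromatise by elimination.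
  - The 5-hydroxyl emerges on the α face, so the aryl ether would have to be made with retention.
  - Benzyl removal at the end means hydrogenolysis next to the C5–O bond.
- Comparison: if the photochemistry worked this road would be shorter than the chosen one and is the better plan in step economy. The chosen plan sets against it a purchased absolute configuration, facial selectivities fixed by a rigid acetonide, and an ether formation that uses inversion.

**Alternative 2:** The cut is C4a–C5. The precursor is the aryl glycoside A5, a manno-configured 6-deoxyhex-5-enopyranoside that already carries the chromonyl ether at the anomeric carbon.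

In the forward step isopropoxytitanium trichloride A6 would cleave the ring C1–O5 bond of A5. The titanium enolate carbon (future C4a) would add to the aryloxy-substituted oxocarbenium carbon (future C5) in a Ferrier-type carbocyclisation, giving the cyclohexanone A7.

- Merits: C6, C7 and C8 come from the sugar with the right 2,3-cis-3,4-trans pattern. The aryl ether is made by glycosylation chemistry. The ketone appears at C8a with a C4a methylene, the pattern a pyranone annulation wants. In this last respect it is better than the chosen plan, which must oxidise C8a and reduce C5.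
- Weak points:
  - Retention of an aryloxy aglycon in this rearrangement is less secure than for alkyl glycosides, since the Lewis acid A6 can also ionise the exocyclic C1–OAr bond, and the C5 configuration is set in the aldol-type closure.
  - A7 is a β-aryloxy ketone with enolisable C4a hydrogens, so loss of the phenoxide threatens every later enolate step.
  - C4a versus C8 enolisation must be controlled.
  - The valuable aryl half is carried through many steps, and benzyl ethers again force a final hydrogenolysis.
- Comparison: the chosen plan pays three steps for the C8a oxidation, but it joins the halves last and never has C4a sp3 beside the aryl ether.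

**Alternative 3:** The cut is C2–C3 in both heterocycles at once. The precursor is the bis(methyl ketone) A8, and the acyl donor is methyl 3-phenylpropanoate (A9).

In the forward step an excess of lithium hexamethyldisilazide A10 would form both methyl ketone enolates, and A9 would acylate them to the bis(1,3-diketone) A11. Acid would then close both pyranones, the carbocyclic one by displacing the vinylogous ester methoxy group.

- Merits: it uses the hidden symmetry of the two phenethylpyranone arms, forms both heterocycles in two operations from one cheap ester, and keeps C8a (enol ether) and C5 (sp3) distinct. In heterocycle construction it is more economical than the chosen plan, which builds the two pyranones separately (steps 8 and 10).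
- Weak points:
  - The step creates no ring and no stereocentre. A8, with all four stereocentres and the aryl ether, still has to come from another strategy.
  - Three acidic sites, counting the phenol, demand a large excess of the base A10 next to a C5 aryloxy group that can be eliminated from the extended enolate, and next to a Michael-accepting vinylogous ester.
  - Benzyl ethers recur.
- Comparison: it is an endgame tactic, not a route to the carbocycle. The chosen plan uses the same Claisen logic only for the robust aromatic half, and sets against the lost convergence an ether formation that is postponed until both pyranones are complete.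

Key step: step 2

## Route

Step 1
Reactants: 1 (1S,2S)-3-bromocyclohexa-3,5-diene-1,2-diol
Product: 2 (3aS,7aS)-4-bromo-2,2-dimethyl-3a,7a-dihydro-1,3-benzodioxole
Conditions: 2,2-dimethoxypropane, TsOH·H2O (cat.), acetone, 0 °C → rt
Reagents that add atoms: 2,2-dimethoxypropane COC(C)(C)OC
Why: Acid-catalysed transketalisation closes the dioxolane on the cis-diol without touching the carbinol stereocentres; the acetonide blocks dehydration to the phenol and becomes the facial control element.

Step 2
Reactants: 2 (3aS,7aS)-4-bromo-2,2-dimethyl-3a,7a-dihydro-1,3-benzodioxole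
Product: 3 bromo endoperoxide (2,3-dioxabicyclo[2.2.2]oct-5-ene with Br on the bridgehead that becomes C5 and the isopropylidenedioxy group anti to the peroxide bridge)
Conditions: O2, tetraphenylporphyrin (cat.), visible light (white LED), CH2Cl2, −30 °C
Reagents that add atoms: dioxygen O=O
Why: Tetraphenylporphyrin-sensitised singlet oxygen acts as a two-atom dienophile and adds in a concerted, suprafacial [4+2] cycloaddition across the termini of the ring-locked s-cis diene of 2, the bromine-bearing carbon (future C5) and the CH terminus (future C8). The closest known reaction type is the photooxygenation of cyclohexa-1,3-dienes and of arene cis-dihydrodiol acetonides to 2,3-dioxabicyclo[2.2.2]oct-5-enes. The new six-membered 1,2-dioxane ring is closed by the cycloaddition itself, both C–O bonds forming on one face in a single event, which is why the C5 and C8 oxygens are cis and why the remaining double bond lies between the future C4a and C8a. Both new stereocentres are controlled by the cis-fused dioxolane, which shields the β face so that oxygen approaches the convex α face; the absolute sense is inherited from the enzymatically set carbinol centres of 1. The step needs facial selectivity anti to the acetonide, preference for [4+2] over the ene reaction, and a rate above that of Diels–Alder dimerisation of 2. The rigid bicyclic acetonide secures the first, the ring-locked s-cis diene makes the concerted [4+2] far faster than the ene reaction, whose only allylic hydrogens sit on the oxygen-bearing, electron-poor carbinol carbons, and low temperature, dilution and freshly made 2 address the third. The vinylic bromine is tolerated by the electrophilic oxidant and is what lets the peroxide collapse regioselectively to the C5 ketone in step 3.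

Step 3
Reactants: 3 bromo endoperoxide
Product: 4 (3aS,7R,7aS)-7-hydroxy-2,2-dimethyl-7,7a-dihydro-1,3-benzodioxol-4(3aH)-one
Conditions: thiourea, MeOH, 0 °C → rt
Reagents that add atoms: none
Why: Thiourea reduces the O–O bond; the bromo alkoxide at C5 expels bromide to give the C5 ketone while C8 keeps its oxygen and configuration, the known collapse of halogenated diene endoperoxides to 4-hydroxy enones.

Step 4
Reactants: 4 (3aS,7R,7aS)-7-hydroxy-2,2-dimethyl-7,7a-dihydro-1,3-benzodioxol-4(3aH)-one
Product: 5 (3aS,7R,7aR)-7-[(tert-butyldimethylsilyl)oxy]-2,2-dimethyl-7,7a-dihydro-1,3-benzodioxol-4(3aH)-one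
Conditions: TBSCl, imidazole, DMF, 0 °C → rt
Reagents that add atoms: tert-butyldimethylsilyl chloride CC(C)(C)[Si](C)(C)Cl
Why: Standard silylation of a secondary allylic alcohol; the silyl ether distinguishes O8 from the later C5 hydroxyl and is acid-labile like the other protecting groups.

Step 5
Reactants: 5 (3aS,7R,7aR)-7-[(tert-butyldimethylsilyl)oxy]-2,2-dimethyl-7,7a-dihydro-1,3-benzodioxol-4(3aH)-one
Product: 7 3-(phenylthio) enone (silyl enone 5 carrying SPh on the β-carbon, the future C8a), via β-phenylthio ketone 6 (not isolated)
Conditions: PhSH, Et3N (cat.), CH2Cl2, 0 °C; then N-chlorosuccinimide, NaHCO3, 0 °C → rt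
Reagents that add atoms: thiophenol Sc1ccccc1
Why: Thia-Michael addition followed by N-chlorosuccinimide oxidation of the β-sulfenyl ketone (Pummerer-type chlorination at the sulfur-bearing carbon, then loss of HCl through the acidic C4a–H) is an established way to turn an enone into its 3-(phenylthio) enone. It raises C8a to the ketone oxidation level while C5 and C8a stay chemically distinct; the configuration at the sulfur-bearing carbon of 6 is of no consequence.

Step 6
Reactants: 7 3-(phenylthio) enone
Product: 8 3-(pyrrolidin-1-yl) enone (vinylogous amide with nitrogen on the future C8a)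
Conditions: pyrrolidine (3 equiv), MeCN, rt → 50 °C
Reagents that add atoms: pyrrolidine C1CCNC1
Why: Addition–elimination of a secondary amine at the β-carbon of a vinylogous thioester (vinylogous transamidation) with thiophenoxide as leaving group; the nitrogen donor makes C4a nucleophilic.

Step 7
Reactants: 9 2,2,6-trimethyl-4H-1,3-dioxin-4-one; 10 benzyl bromide
Product: 11 2,2-dimethyl-6-(2-phenylethyl)-4H-1,3-dioxin-4-one
Conditions: LiN(iPr)2, THF, DMPU, −78 °C → −40 °C
Reagents that add atoms: none
Why: Deprotonation of the dioxinone gives the vinylogous ester dienolate, which is alkylated at the exocyclic γ-carbon by the benzylic bromide.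

Step 8
Reactants: 8 3-(pyrrolidin-1-yl) enone; 11 2,2-dimethyl-6-(2-phenylethyl)-4H-1,3-dioxin-4-one
Product: 13 8α-[(tert-butyldimethylsilyl)oxy]-6β,7β-(isopropylidenedioxy)-2-(2-phenylethyl)-7,8-dihydro-4H-chromene-4,5(6H)-dione, via acylketene 12 (not isolated)
Conditions: 11 (2.5 equiv), toluene, 110 °C
Reagents that add atoms: none
Why: Thermal retro-[4+2] of the dioxinone releases acetone and the acylketene 12, which undergoes the known formal [4+2] annulation of acylketenes with enamines: C4a attacks the ketene carbon (C4–C4a), the enolate oxygen closes on the iminium carbon C8a (O1–C8a), and β-elimination of pyrrolidine gives the γ-pyranone. Oxygen can only close on the nitrogen-bearing carbon, so the ring is fused in the required sense and the C5 ketone is left intact.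

Step 9
Reactants: 13 8α-silyloxy-6β,7β-(isopropylidenedioxy)-4,5-dione
Product: 14 5β-hydroxy-8α-[(tert-butyldimethylsilyl)oxy]-6β,7β-(isopropylidenedioxy)-2-(2-phenylethyl)-5,6,7,8-tetrahydro-4H-chromen-4-one
Conditions: NaBH4, CeCl3·7H2O, MeOH, −78 °C
Reagents that add atoms: none
Why: Luche reduction: the cerium-activated C5 ketone is reduced in preference to the pyranone carbonyl, and hydride is delivered to the α face, anti to the cis-fused dioxolane and to the C6–O bond (Felkin–Anh), so the new C5 hydroxyl should be β, cis to O6.

Step 10
Reactants: 15 1-(2-hydroxy-4,5-dimethoxyphenyl)ethan-1-one; 16 ethyl 3-phenylpropanoate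
Product: 18 6,7-dimethoxy-2-(2-phenylethyl)-4H-chromen-4-one, via 1,3-diketone 17 (not isolated)
Conditions: NaH, THF, 65 °C; then conc. HCl, AcOH, 80 °C
Reagents that add atoms: none
Why: Crossed Claisen condensation of the acetophenone enolate with the ester gives the 1,3-diketone, whose acid-catalysed cyclodehydration through the ortho-phenol is the standard route to 2-substituted chromones.

Step 11
Reactants: 18 6,7-dimethoxy-2-(2-phenylethyl)-4H-chromen-4-one
Product: 19 6,7-dihydroxy-2-(2-phenylethyl)-4H-chromen-4-one
Conditions: BBr3, CH2Cl2, −78 °C → rt; then H2O
Reagents that add atoms: none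
Why: Lewis-acid cleavage of aryl methyl ethers; the chromone and the alkyl chain are inert.

Step 12
Reactants: 19 6,7-dihydroxy-2-(2-phenylethyl)-4H-chromen-4-one
Product: 20 6-hydroxy-7-(methoxymethoxy)-2-(2-phenylethyl)-4H-chromen-4-one
Conditions: MOMCl (1.05 equiv), K2CO3 (1.1 equiv), acetone, 0 °C
Reagents that add atoms: chloromethyl methyl ether COCCl
Why: Williamson alkylation with one equivalent of weak base: the 7-OH, para to the C4 carbonyl, is the more acidic phenol and is alkylated selectively, leaving the 6-OH free.

Step 13
Reactants: 14 5β-hydroxy-8α-silyloxy-6β,7β-(isopropylidenedioxy)tetrahydrochromone; 20 6-hydroxy-7-(methoxymethoxy)-2-(2-phenylethyl)-4H-chromen-4-one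
Product: 21 protected dimer (5α-aryl ether of the tetrahydrochromone with the 6β,7β-acetonide and the 8α-silyl ether; the aryl group is 7-(methoxymethoxy)-4-oxo-2-(2-phenylethyl)-4H-chromen-6-yl)
Conditions: PPh3, DIAD, toluene, 0 °C → rt
Reagents that add atoms: none
Why: Mitsunobu etherification: the C5 oxyphosphonium ion is displaced by the phenoxide of 20 in an SN2 reaction with inversion, the nucleophile entering on the α face anti to the acetonide, which sets C5 (S) trans to O6 and cis to O8.

Step 14
Reactants: 21 protected dimer
Product: 22 (5S,6S,7R,8S)-6,7,8-trihydroxy-5-{[7-hydroxy-4-oxo-2-(2-phenylethyl)-4H-chromen-6-yl]oxy}-2-(2-phenylethyl)-5,6,7,8-tetrahydro-4H-chromen-4-one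
Conditions: 2 M aq. HCl, THF, rt → 40 °C
Reagents that add atoms: none
Why: Acid hydrolysis removes the isopropylidene ketal, the silyl ether and the methoxymethyl acetal in one operation without touching any stereocentre.

## Compound list

1 | (1S,2S)-3-bromocyclohexa-3,5-diene-1,2-diol | BrC1=CC=C[C@H](O)[C@@H]1O | starting material
2 | (3aS,7aS)-4-bromo-2,2-dimethyl-3a,7a-dihydro-1,3-benzodioxole | BrC1=CC=C[C@@H]2OC(C)(C)O[C@H]12 | intermediate
3 | bromo endoperoxide: 2,3-dioxabicyclo[2.2.2]oct-5-ene, Br on the bridgehead (future C5), isopropylidenedioxy group anti to the peroxide bridge | Br[C@@]12C=C[C@@H](OO1)[C@@H]1OC(C)(C)O[C@H]21 | intermediate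
4 | (3aS,7R,7aS)-7-hydroxy-2,2-dimethyl-7,7a-dihydro-1,3-benzodioxol-4(3aH)-one | O=C1C=C[C@@H](O)[C@@H]2OC(C)(C)O[C@H]12 | intermediate
5 | (3aS,7R,7aR)-7-[(tert-butyldimethylsilyl)oxy]-2,2-dimethyl-7,7a-dihydro-1,3-benzodioxol-4(3aH)-one | O=C1C=C[C@@H](O[Si](C)(C)C(C)(C)C)[C@@H]2OC(C)(C)O[C@H]12 | intermediate
6 | β-phenylthio ketone: thiophenol adduct of 5, SPh on the future C8a, drawn trans to the silyloxy group | O=C1C[C@H](Sc2ccccc2)[C@@H](O[Si](C)(C)C(C)(C)C)[C@@H]2OC(C)(C)O[C@H]12 | intermediate
7 | 3-(phenylthio) enone: 5 with SPh on the β-carbon (future C8a) | O=C1C=C(Sc2ccccc2)[C@@H](O[Si](C)(C)C(C)(C)C)[C@@H]2OC(C)(C)O[C@H]12 | intermediate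
8 | 3-(pyrrolidin-1-yl) enone: 5 with pyrrolidin-1-yl on the β-carbon (future C8a) | O=C1C=C(N3CCCC3)[C@@H](O[Si](C)(C)C(C)(C)C)[C@@H]2OC(C)(C)O[C@H]12 | intermediate
9 | 2,2,6-trimethyl-4H-1,3-dioxin-4-one | CC1=CC(=O)OC(C)(C)O1 | starting material
10 | benzyl bromide | BrCc1ccccc1 | starting material
11 | 2,2-dimethyl-6-(2-phenylethyl)-4H-1,3-dioxin-4-one | CC1(C)OC(CCc2ccccc2)=CC(=O)O1 | intermediate
12 | acylketene: 3-oxo-5-phenylpent-1-en-1-one | O=C=CC(=O)CCc1ccccc1 | intermediate
13 | 8α-[(tert-butyldimethylsilyl)oxy]-6β,7β-(isopropylidenedioxy)-2-(2-phenylethyl)-7,8-dihydro-4H-chromene-4,5(6H)-dione | O=c1cc(CCc2ccccc2)oc2c1C(=O)[C@H]1OC(C)(C)O[C@H]1[C@@H]2O[Si](C)(C)C(C)(C)C | intermediate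
14 | 5β-hydroxy-8α-[(tert-butyldimethylsilyl)oxy]-6β,7β-(isopropylidenedioxy)-2-(2-phenylethyl)-5,6,7,8-tetrahydro-4H-chromen-4-one | O=c1cc(CCc2ccccc2)oc2c1[C@@H](O)[C@H]1OC(C)(C)O[C@H]1[C@@H]2O[Si](C)(C)C(C)(C)C | intermediate
15 | 1-(2-hydroxy-4,5-dimethoxyphenyl)ethan-1-one | CC(=O)c1cc(OC)c(OC)cc1O | starting material
16 | ethyl 3-phenylpropanoate | CCOC(=O)CCc1ccccc1 | starting material
17 | 1-(2-hydroxy-4,5-dimethoxyphenyl)-5-phenylpentane-1,3-dione | O=C(CC(=O)CCc1ccccc1)c1cc(OC)c(OC)cc1O | intermediate
18 | 6,7-dimethoxy-2-(2-phenylethyl)-4H-chromen-4-one | O=c1cc(CCc2ccccc2)oc2cc(OC)c(OC)cc12 | intermediate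
19 | 6,7-dihydroxy-2-(2-phenylethyl)-4H-chromen-4-one | O=c1cc(CCc2ccccc2)oc2cc(O)c(O)cc12 | intermediate
20 | 6-hydroxy-7-(methoxymethoxy)-2-(2-phenylethyl)-4H-chromen-4-one | O=c1cc(CCc2ccccc2)oc2cc(OCOC)c(O)cc12 | intermediate
21 | protected dimer: 5α-{[7-(methoxymethoxy)-4-oxo-2-(2-phenylethyl)-4H-chromen-6-yl]oxy}-8α-[(tert-butyldimethylsilyl)oxy]-6β,7β-(isopropylidenedioxy)-2-(2-phenylethyl)-5,6,7,8-tetrahydro-4H-chromen-4-one | O=c1cc(CCc2ccccc2)oc2c1[C@H](Oc1cc3c(=O)cc(CCc4ccccc4)oc3cc1OCOC)[C@H]1OC(C)(C)O[C@H]1[C@@H]2O[Si](C)(C)C(C)(C)C | intermediate
22 | (5S,6S,7R,8S)-6,7,8-trihydroxy-5-{[7-hydroxy-4-oxo-2-(2-phenylethyl)-4H-chromen-6-yl]oxy}-2-(2-phenylethyl)-5,6,7,8-tetrahydro-4H-chromen-4-one | O=c1cc(CCc2ccccc2)oc2c1[C@H](Oc1cc3c(=O)cc(CCc4ccccc4)oc3cc1O)[C@@H](O)[C@@H](O)[C@@H]2O | target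

## Step count and risks

Total step count: 14. Longest linear sequence: 10 steps (1, 2, 3, 4, 5, 6, 8, 9, 13, 14) from diol 1.

Least certain steps:

**Step 2 (key step).** Diels–Alder dimerisation of the diene 2 may outrun the photooxygenation, and the halogenated peroxide may decompose (O–O homolysis or rearrangement to a bis-epoxide) before it is reduced. The fallback replaces the cycloaddition by a stepwise 1,4-oxygenation and sets out from 2. Peracid epoxidation of the bromine-free double bond on the α face should give the vinyl epoxide F1. Opening at the allylic carbon with phenylselenide (PhSeSePh, NaBH4, EtOH) should give the trans hydroxy selenide F2. Oxidation with H2O2 triggers the [2,3]-sigmatropic selenoxide rearrangement, which carries oxygen to the bromine-bearing carbon and moves the double bond to C4a=C8a. The resulting bromo selenenate collapses to the C5 ketone, and the route is rejoined at 4.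

**Step 5.** After S-chlorination the sulfur may be eliminated again, returning 5, instead of the Pummerer-type oxidation. Over-chlorination and acid cleavage of the acetonide by the HCl formed are further risks. The fallback abandons the heteroatom relay and sets out from 5. α-Iodination (I2, pyridine) should give the 2-iodo enone F3. Carbonylative Sonogashira coupling with 4-phenylbut-1-yne (CO, PdCl2(PPh3)2, CuI, Et3N) should give the ynone F4. Conjugate hydration of the ynone and oxa-Michael closure on C8a give the dihydropyranone F5, and DDQ dehydrogenation across C4a–C8a rejoins the route at 13, bypassing steps 6 and 8.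

**Step 8.** The hindered vinylogous amide may be too weak a nucleophile at C4a, so that the acylketene is lost to dimerisation or to the liberated amine. Base- and heat-induced β-elimination of the C7 oxygen at 110 °C is the second danger. The fallback builds the same ring stepwise and sets out from 8. C-Acetylation at C4a (acetyl chloride, pyridine) should give the 2-acetyl enaminone F6. Claisen condensation of its LiN(SiMe3)2 enolate with the ester 16 should give the diketone F7. Mild acid (TsOH, toluene) closes the enol oxygen on C8a with loss of pyrrolidine, which rejoins the route at 13.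

**Step 13.** The activated C5 oxyphosphonium ion may ionise (assisted by O1) before displacement. That would cost stereospecificity or lead to elimination toward C6 and aromatisation. Hydrogen bonding of the 5-hydroxyl to the C4 carbonyl may also slow activation. The fallback uses an acid-catalysed cationic substitution under steric control instead and sets out from 14. Cl3CCN with catalytic DBU should give the trichloroacetimidate F8. Catalytic TMSOTf at −78 °C in the presence of 20 should then deliver the phenol to the O1-stabilised cation on the α face, anti to the acetonide, and rejoin the route at 21.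

**Step 14.** The C5–O(aryl) bond may ionise, or the polyol ring may dehydrate and aromatise, while the slowest protecting group is still being hydrolysed. The fallback separates the deprotections and sets out from 21. Bu4NF buffered with AcOH should remove the silyl group to give the 8-alcohol F9. A sulfonic acid resin in aqueous methanol at room temperature should then cleave the acetonide and the methoxymethyl acetal, reaching 22.

## Further compounds

F1 | step 2 | vinyl epoxide: α-epoxide of the bromine-free double bond of 2 | BrC1=C[C@H]2O[C@H]2[C@@H]2OC(C)(C)O[C@H]12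
F2 | step 2 | hydroxy selenide: allylic phenylselanyl group (β) trans to the new hydroxyl (α) | BrC1=C[C@H]([Se]c2ccccc2)[C@@H](O)[C@@H]2OC(C)(C)O[C@H]12
F3 | step 5 | 2-iodo enone: 5 iodinated at the α-carbon (future C4a) | O=C1C(I)=C[C@@H](O[Si](C)(C)C(C)(C)C)[C@@H]2OC(C)(C)O[C@H]12
F4 | step 5 | ynone: 5 carrying a 5-phenylpent-2-ynoyl group on the α-carbon (future C4a) | O=C1C(C(=O)C#CCCc3ccccc3)=C[C@@H](O[Si](C)(C)C(C)(C)C)[C@@H]2OC(C)(C)O[C@H]12
F5 | step 5 | dihydropyranone: 4a,8a-dihydro form of 13, ring-fusion configuration undefined | O=C1C=C(CCc2ccccc2)OC2C1C(=O)[C@H]1OC(C)(C)O[C@H]1[C@@H]2O[Si](C)(C)C(C)(C)C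
F6 | step 8 | 2-acetyl enaminone: 8 acetylated at the α-carbon (future C4a) | O=C1C(C(C)=O)=C(N3CCCC3)[C@@H](O[Si](C)(C)C(C)(C)C)[C@@H]2OC(C)(C)O[C@H]12
F7 | step 8 | diketone: 8 carrying a 3-oxo-5-phenylpentanoyl group on the α-carbon (future C4a) | O=C1C(C(=O)CC(=O)CCc3ccccc3)=C(N4CCCC4)[C@@H](O[Si](C)(C)C(C)(C)C)[C@@H]2OC(C)(C)O[C@H]12
F8 | step 13 | 5β-trichloroacetimidate of 14 | O=c1cc(CCc2ccccc2)oc2c1[C@@H](OC(=N)C(Cl)(Cl)Cl)[C@H]1OC(C)(C)O[C@H]1[C@@H]2O[Si](C)(C)C(C)(C)C
F9 | step 14 | 8-alcohol: 21 without the silyl group | O=c1cc(CCc2ccccc2)oc2c1[C@H](Oc1cc3c(=O)cc(CCc4ccccc4)oc3cc1OCOC)[C@H]1OC(C)(C)O[C@H]1[C@@H]2O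
A1 | alternative 1 | 2-(benzyloxymethyl)-3-formyl-6-(2-phenylethyl)-4H-pyran-4-one | O=Cc1c(COCc2ccccc2)oc(CCc2ccccc2)cc1=O
A2 | alternative 1 | (E)-1,2-bis(phenylsulfonyl)ethene | O=S(=O)(/C=C/S(=O)(=O)c1ccccc1)c1ccccc1
A3 | alternative 1 | titanium tetraisopropoxide, Ti(OiPr)4 | CC(C)O[Ti](OC(C)C)(OC(C)C)OC(C)C
A4 | alternative 1 | 8-benzyloxy-5-hydroxy-6,7-bis(phenylsulfonyl)-2-(2-phenylethyl)-5,6,7,8-tetrahydrochromone | O=c1cc(CCc2ccccc2)oc2c1[C@H](O)[C@@H](S(=O)(=O)c1ccccc1)[C@H](S(=O)(=O)c1ccccc1)[C@@H]2OCc1ccccc1
A5 | alternative 2 | 7-(benzyloxy)-4-oxo-2-(2-phenylethyl)-4H-chromen-6-yl 2,3,4-tri-O-benzyl-6-deoxy-α-D-lyxo-hex-5-enopyranoside | C=C1O[C@H](Oc2cc3c(=O)cc(CCc4ccccc4)oc3cc2OCc2ccccc2)[C@@H](OCc2ccccc2)[C@@H](OCc2ccccc2)[C@@H]1OCc1ccccc1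
A6 | alternative 2 | isopropoxytitanium trichloride, Ti(OiPr)Cl3 | CC(C)O[Ti](Cl)(Cl)Cl
A7 | alternative 2 | 5-(chromon-6-yloxy)-2,3,4-tris(benzyloxy)cyclohexanone (C8a ketone, C4a methylene) | O=C1C[C@H](Oc2cc3c(=O)cc(CCc4ccccc4)oc3cc2OCc2ccccc2)[C@@H](OCc2ccccc2)[C@@H](OCc2ccccc2)[C@@H]1OCc1ccccc1
A8 | alternative 3 | bis(methyl ketone): vinylogous ester with a C4a acetyl group and a 5-aryloxy group bearing the ortho-hydroxyacetophenone unit | COC1=C(C(C)=O)[C@H](Oc2cc(C(C)=O)c(O)cc2OCc2ccccc2)[C@@H](OCc2ccccc2)[C@@H](OCc2ccccc2)[C@@H]1OCc1ccccc1
A9 | alternative 3 | methyl 3-phenylpropanoate | COC(=O)CCc1ccccc1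
A10 | alternative 3 | lithium hexamethyldisilazide, LiN(SiMe3)2 | [Li]N([Si](C)(C)C)[Si](C)(C)C
A11 | alternative 3 | bis(1,3-diketone) carrying both 3-oxo-5-phenylpentanoyl chains | COC1=C(C(=O)CC(=O)CCc2ccccc2)[C@H](Oc2cc(C(=O)CC(=O)CCc3ccccc3)c(O)cc2OCc2ccccc2)[C@@H](OCc2ccccc2)[C@@H](OCc2ccccc2)[C@@H]1OCc1ccccc1
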